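## Retrosynthetic overview

1. Target ⇐ sevenfold deallylation of a hepta-allyl precursor ⇐ O-acylation of an (R)-aryl-lactate alcohol (fragment B) by a cinnamic acid (fragment A).
2. Fragment A ⇐ Knoevenagel–Doebner condensation of an aryl aldehyde with malonic acid ⇐ acetal hydrolysis ⇐ (Z)-α-aryloxy-acrylate.
3. Key C–C bond: intermolecular aldol addition of the lithium enolate of an allyl aryloxyacetate to 3,4-bis(allyloxy)benzaldehyde, then E1cB dehydration to the (Z)-enol ether; both partners come from protocatechualdehyde.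
4. Fragment B ⇐ Evans imide enolate hydroxylation (Davis oxaziridine, (R)-4-benzyl-2-oxazolidinone) of the 3-arylpropanoyl imide from dihydrocaffeic acid, then transesterification with allyl alcohol.
5. No ring is constructed: the three benzene rings are carried in intact from protocatechualdehyde (two rings) and dihydrocaffeic acid (one ring).

Assumption: allyl bromoacetate, trans-2-(phenylsulfonyl)-3-phenyloxaziridine and (R)-4-benzyl-2-oxazolidinone are bought as catalogue items; "allyl" means prop-2-en-1-yl throughout.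

## Route

Step 1
Reactants: 1 3,4-dihydroxybenzaldehyde (protocatechualdehyde)
Product: 2 3,4-bis(allyloxy)benzaldehyde
Conditions: allyl bromide (2.5 equiv), K2CO3 (3 equiv), DMF, 60 °C
Reagents that add atoms: allyl bromide, C=CCBr
Why: Williamson ether synthesis; both phenoxides are alkylated by SN2 on the allylic bromide while the aldehyde is inert to carbonate.

Step 2
Reactants: 1 3,4-dihydroxybenzaldehyde
Product: 3 4-(allyloxy)-3-hydroxybenzaldehyde
Conditions: allyl bromide (1.05 equiv), NaHCO3 (1.5 equiv), NaI (0.3 equiv), DMF, 40 °C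
Reagents that add atoms: allyl bromide, C=CCBr
Why: Regioselective Williamson etherification; hydrogencarbonate deprotonates only the more acidic 4-OH (para to the formyl group), so mono-alkylation occurs there.

Step 3
Reactants: 3 4-(allyloxy)-3-hydroxybenzaldehyde
Product: 4 allyl 2-[2-(allyloxy)-5-formylphenoxy]acetate
Conditions: allyl bromoacetate (1.2 equiv), K2CO3 (1.5 equiv), acetone, reflux
Reagents that add atoms: allyl bromoacetate, BrCC(=O)OCC=C
Why: Williamson etherification of the remaining phenol with a highly reactive α-bromo ester installs the aryloxyacetate that becomes the aldol donor.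

Step 4
Reactants: 4 allyl 2-[2-(allyloxy)-5-formylphenoxy]acetate
Product: 5 allyl 2-[2-(allyloxy)-5-(1,3-dioxolan-2-yl)phenoxy]acetate
Conditions: Me3SiOCH2CH2OSiMe3 (1.5 equiv), Me3SiOSO2CF3 (5 mol %), CH2Cl2, −78 to −20 °C; pyridine quench
Reagents that add atoms: 1,2-bis(trimethylsilyloxy)ethane, C[Si](C)(C)OCCO[Si](C)(C)C
Why: Noyori acetalisation masks the aldehyde under aprotic, low-temperature conditions that cannot transesterify the allyl ester, so the donor cannot self-condense in the aldol step.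

Step 5
Reactants: 5 allyl 2-[2-(allyloxy)-5-(1,3-dioxolan-2-yl)phenoxy]acetate; 2 3,4-bis(allyloxy)benzaldehyde
Product: 7 allyl 3-[3,4-bis(allyloxy)phenyl]-2-[2-(allyloxy)-5-(1,3-dioxolan-2-yl)phenoxy]-3-hydroxypropanoate (racemic syn/anti mixture), via lithium enolate 6 (not isolated)
Conditions: LiN(i-Pr)2 (1.1 equiv, commercial solution), THF, −78 °C, ester added slowly; then 2 (1.1 equiv), −78 °C, 1 h; AcOH quench at −78 °C
Reagents that add atoms: none
Why: Directed intermolecular aldol addition; the kinetically formed ester enolate adds to the non-enolisable aldehyde at −78 °C faster than it can rearrange or self-condense, and both new stereocentres are erased in step 6, so their ratio is irrelevant.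

Step 6
Reactants: 7 allyl 3-[3,4-bis(allyloxy)phenyl]-2-[2-(allyloxy)-5-(1,3-dioxolan-2-yl)phenoxy]-3-hydroxypropanoate
Product: 9 allyl (Z)-2-[2-(allyloxy)-5-(1,3-dioxolan-2-yl)phenoxy]-3-[3,4-bis(allyloxy)phenyl]prop-2-enoate, via mesylate 8 (not isolated)
Conditions: MsCl (1.5 equiv), Et3N (3 equiv), CH2Cl2, 0 °C; then 1,8-diazabicyclo[5.4.0]undec-7-ene (DBU, 3 equiv), 0 °C to rt
Reagents that add atoms: none
Why: Mesylation followed by E1cB elimination through the ester enolate funnels both diastereomers to the conjugated enol ether, whose (Z)-geometry (aryl trans to the ester, cis to the aryloxy group) is the thermodynamically favoured one; any minor (E)-isomer is removed by chromatography.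

Step 7
Reactants: 9 allyl (Z)-2-[2-(allyloxy)-5-(1,3-dioxolan-2-yl)phenoxy]-3-[3,4-bis(allyloxy)phenyl]prop-2-enoate
Product: 10 allyl (Z)-2-[2-(allyloxy)-5-formylphenoxy]-3-[3,4-bis(allyloxy)phenyl]prop-2-enoate
Conditions: 1 M HCl, THF, 0 °C to rt
Reagents that add atoms: water, O
Why: Acid-catalysed acetal hydrolysis of an electron-rich aryl dioxolane is fast under mild conditions, whereas the ester-conjugated aryl enol ether and the allyl groups are not protonated productively.

Step 8
Reactants: 10 allyl (Z)-2-[2-(allyloxy)-5-formylphenoxy]-3-[3,4-bis(allyloxy)phenyl]prop-2-enoate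
Product: 11 (E)-3-{4-(allyloxy)-3-[((Z)-1-(allyloxycarbonyl)-2-[3,4-bis(allyloxy)phenyl]vinyl)oxy]phenyl}prop-2-enoic acid (fragment A)
Conditions: malonic acid (3 equiv), pyridine, piperidine (0.1 equiv), 80 °C; then cold 1 M HCl
Reagents that add atoms: malonic acid, OC(=O)CC(=O)O
Why: Knoevenagel–Doebner condensation (aldol-type addition, dehydration, decarboxylation) gives the (E)-cinnamic acid directly as the free acid, so it is differentiated from the allyl ester already present.

Step 9
Reactants: 12 3-(3,4-dihydroxyphenyl)propanoic acid (dihydrocaffeic acid)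
Product: 14 3-[3,4-bis(allyloxy)phenyl]propanoic acid, via triallyl ester 13 (not isolated)
Conditions: allyl bromide (4 equiv), K2CO3 (4 equiv), DMF, 60 °C; then 2 M NaOH, MeOH/THF, rt; then 1 M HCl
Reagents that add atoms: allyl bromide, C=CCBr; sodium hydroxide, [Na+].[OH-]
Why: Exhaustive Williamson/carboxylate alkylation followed by saponification of the only ester leaves the two aryl allyl ethers, which are inert to hydroxide.

Step 10
Reactants: 14 3-[3,4-bis(allyloxy)phenyl]propanoic acid; 15 (R)-4-benzyl-2-oxazolidinone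
Product: 17 (R)-4-benzyl-3-{3-[3,4-bis(allyloxy)phenyl]propanoyl}oxazolidin-2-one, via pivalic mixed anhydride 16 (not isolated)
Conditions: pivaloyl chloride (1.1 equiv), Et3N (2.5 equiv), THF, −20 °C; then LiCl (1.2 equiv), 15, −20 °C to rt
Reagents that add atoms: none
Why: Mixed-anhydride N-acylation of the auxiliary; the oxazolidinone attacks the unhindered carbonyl of the pivalic mixed anhydride.

Step 11
Reactants: 17 (R)-4-benzyl-3-{3-[3,4-bis(allyloxy)phenyl]propanoyl}oxazolidin-2-one
Product: 19 (R)-4-benzyl-3-{(R)-3-[3,4-bis(allyloxy)phenyl]-2-hydroxypropanoyl}oxazolidin-2-one, via sodium enolate 18 (not isolated)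
Conditions: NaN(SiMe3)2 (1.1 equiv), THF, −78 °C; then trans-2-(phenylsulfonyl)-3-phenyloxaziridine (1.5 equiv), −78 °C; then (±)-camphorsulfonic acid in THF, −78 °C
Reagents that add atoms: trans-2-(phenylsulfonyl)-3-phenyloxaziridine (Davis oxaziridine), O=S(=O)(c1ccccc1)N1OC1c1ccccc1
Why: Evans imide enolate hydroxylation; the chelated (Z)-enolate is oxidised by the Davis oxaziridine on the face opposite the C4 benzyl group of the (R)-auxiliary, which sets the new α-stereocentre as (R) (about 95:5, minor diastereomer removed by chromatography).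

Step 12
Reactants: 19 (R)-4-benzyl-3-{(R)-3-[3,4-bis(allyloxy)phenyl]-2-hydroxypropanoyl}oxazolidin-2-one
Product: 20 allyl (R)-3-[3,4-bis(allyloxy)phenyl]-2-hydroxypropanoate (fragment B)
Conditions: MeMgBr (2.2 equiv) added to allyl alcohol/CH2Cl2 at 0 °C, then 19, 0 °C, 30 min; 1 M HCl quench
Reagents that add atoms: allyl alcohol, C=CCO
Why: Magnesium-alkoxide transesterification; magnesium chelated between the α-alkoxide and the exocyclic carbonyl directs allyloxide to the exocyclic acyl group, releasing the auxiliary without epimerising the α-stereocentre.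

Step 13
Reactants: 11 (E)-3-{4-(allyloxy)-3-[((Z)-1-(allyloxycarbonyl)-2-[3,4-bis(allyloxy)phenyl]vinyl)oxy]phenyl}prop-2-enoic acid; 20 allyl (R)-3-[3,4-bis(allyloxy)phenyl]-2-hydroxypropanoate
Product: 22 allyl (R)-3-[3,4-bis(allyloxy)phenyl]-2-{[(E)-3-{4-(allyloxy)-3-[((Z)-1-(allyloxycarbonyl)-2-[3,4-bis(allyloxy)phenyl]vinyl)oxy]phenyl}prop-2-enoyl]oxy}propanoate (hepta-allyl salvianolic acid H), via acid chloride 21 (not isolated)
Conditions: (COCl)2 (1.5 equiv), N,N-dimethylformamide (cat.), CH2Cl2, 0 °C to rt, evaporate; then 20 (1.1 equiv), pyridine (3 equiv), 4-(dimethylamino)pyridine (0.1 equiv), CH2Cl2, 0 °C to rt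
Reagents that add atoms: none
Why: Acylation of the secondary alcohol by the cinnamoyl chloride under nucleophilic catalysis forms the ester at oxygen only, so the (R)-centre is carried through with retention and the acid chloride has no α-hydrogen through which to form a ketene.

Step 14
Reactants: 22 hepta-allyl salvianolic acid H
Product: 23 salvianolic acid H
Conditions: Pd(PPh3)4 (0.2 equiv), morpholine (25 equiv), degassed THF, rt, argon; then 1 M HCl, reversed-phase chromatography
Reagents that add atoms: none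
Why: Tsuji–Trost deallylation; zerovalent palladium ionises the five aryl allyl ethers and two allyl esters to π-allyl complexes that morpholine traps irreversibly, at room temperature and near-neutral pH where the cinnamate ester, both alkenes, the enol ether and the stereocentre are untouched.

## Compound list

1 | 3,4-dihydroxybenzaldehyde | O=Cc1ccc(O)c(O)c1 | starting material
2 | 3,4-bis(allyloxy)benzaldehyde | O=Cc1ccc(OCC=C)c(OCC=C)c1 | intermediate
3 | 4-(allyloxy)-3-hydroxybenzaldehyde | O=Cc1ccc(OCC=C)c(O)c1 | intermediate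
4 | allyl 2-[2-(allyloxy)-5-formylphenoxy]acetate | O=Cc1ccc(OCC=C)c(OCC(=O)OCC=C)c1 | intermediate
5 | allyl 2-[2-(allyloxy)-5-(1,3-dioxolan-2-yl)phenoxy]acetate | C=CCOC(=O)COc1cc(C2OCCO2)ccc1OCC=C | intermediate
6 | lithium enolate of 5 | [Li]OC(OCC=C)=COc1cc(C2OCCO2)ccc1OCC=C | intermediate (not isolated)
7 | allyl 3-[3,4-bis(allyloxy)phenyl]-2-[2-(allyloxy)-5-(1,3-dioxolan-2-yl)phenoxy]-3-hydroxypropanoate, racemic syn/anti mixture | C=CCOC(=O)C(Oc1cc(C2OCCO2)ccc1OCC=C)C(O)c1ccc(OCC=C)c(OCC=C)c1 | intermediate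
8 | methanesulfonate of 7 | C=CCOC(=O)C(Oc1cc(C2OCCO2)ccc1OCC=C)C(OS(C)(=O)=O)c1ccc(OCC=C)c(OCC=C)c1 | intermediate (not isolated)
9 | allyl (Z)-2-[2-(allyloxy)-5-(1,3-dioxolan-2-yl)phenoxy]-3-[3,4-bis(allyloxy)phenyl]prop-2-enoate | C=CCOc1ccc(C2OCCO2)cc1O/C(=C\c1ccc(OCC=C)c(OCC=C)c1)C(=O)OCC=C | intermediate
10 | allyl (Z)-2-[2-(allyloxy)-5-formylphenoxy]-3-[3,4-bis(allyloxy)phenyl]prop-2-enoate | C=CCOc1ccc(C=O)cc1O/C(=C\c1ccc(OCC=C)c(OCC=C)c1)C(=O)OCC=C | intermediate
11 | (E)-3-{4-(allyloxy)-3-[((Z)-1-(allyloxycarbonyl)-2-[3,4-bis(allyloxy)phenyl]vinyl)oxy]phenyl}prop-2-enoic acid (fragment A) | C=CCOc1ccc(/C=C/C(=O)O)cc1O/C(=C\c1ccc(OCC=C)c(OCC=C)c1)C(=O)OCC=C | intermediate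
12 | 3-(3,4-dihydroxyphenyl)propanoic acid | OC(=O)CCc1ccc(O)c(O)c1 | starting material
13 | allyl 3-[3,4-bis(allyloxy)phenyl]propanoate | C=CCOC(=O)CCc1ccc(OCC=C)c(OCC=C)c1 | intermediate (not isolated)
14 | 3-[3,4-bis(allyloxy)phenyl]propanoic acid | OC(=O)CCc1ccc(OCC=C)c(OCC=C)c1 | intermediate
15 | (R)-4-benzyl-2-oxazolidinone | O=C1N[C@H](Cc2ccccc2)CO1 | starting material
16 | 3-[3,4-bis(allyloxy)phenyl]propanoic pivalic anhydride | CC(C)(C)C(=O)OC(=O)CCc1ccc(OCC=C)c(OCC=C)c1 | intermediate (not isolated)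
17 | (R)-4-benzyl-3-{3-[3,4-bis(allyloxy)phenyl]propanoyl}oxazolidin-2-one | O=C(CCc1ccc(OCC=C)c(OCC=C)c1)N1[C@H](Cc2ccccc2)COC1=O | intermediate
18 | (Z)-sodium enolate of 17 | [Na]O/C(=C\Cc1ccc(OCC=C)c(OCC=C)c1)N1[C@H](Cc2ccccc2)COC1=O | intermediate (not isolated)
19 | (R)-4-benzyl-3-{(R)-3-[3,4-bis(allyloxy)phenyl]-2-hydroxypropanoyl}oxazolidin-2-one | O[C@H](Cc1ccc(OCC=C)c(OCC=C)c1)C(=O)N1[C@H](Cc2ccccc2)COC1=O | intermediate
20 | allyl (R)-3-[3,4-bis(allyloxy)phenyl]-2-hydroxypropanoate (fragment B) | O[C@H](Cc1ccc(OCC=C)c(OCC=C)c1)C(=O)OCC=C | intermediate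
21 | acid chloride of 11 | C=CCOc1ccc(/C=C/C(Cl)=O)cc1O/C(=C\c1ccc(OCC=C)c(OCC=C)c1)C(=O)OCC=C | intermediate (not isolated)
22 | hepta-allyl salvianolic acid H | O=C(/C=C/c1ccc(OCC=C)c(O/C(=C\c2ccc(OCC=C)c(OCC=C)c2)C(=O)OCC=C)c1)O[C@H](Cc1ccc(OCC=C)c(OCC=C)c1)C(=O)OCC=C | intermediate
23 | salvianolic acid H | O=C(/C=C/c1ccc(O)c(O/C(=C\c2ccc(O)c(O)c2)C(=O)O)c1)O[C@H](Cc1ccc(O)c(O)c1)C(=O)O | target

## Step count and risks

Total step count: 14. Longest linear sequence: 9 steps (1 → 3 → 4 → 5 → 7 → 9 → 10 → 11 → 22 → 23; steps 2, 3, 4, 5, 6, 7, 8, 13, 14).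

Three steps most likely to fail:

Step 5 (with its dehydration in step 6). The allyl ester enolate can self-condense or rearrange, the aldolate can revert, and the alkene geometry is only set afterwards. The fallback sets out from 5 (with aldehyde 2) and comes back at 9. The allyl ester of 5 is saponified (LiOH, THF/H2O, 0 °C, acidified only to pH 4–5) to 2-[2-(allyloxy)-5-(1,3-dioxolan-2-yl)phenoxy]acetic acid F1. F1 is condensed with 2 in a Perkin reaction (Ac2O, Et3N, 90 °C, then aqueous NaHCO3), a one-pot aldol-type condensation and dehydration under thermodynamic control. This gives (Z)-2-[2-(allyloxy)-5-(1,3-dioxolan-2-yl)phenoxy]-3-[3,4-bis(allyloxy)phenyl]prop-2-enoic acid F2 with the aryl group trans to the carboxyl. Alkylation of the carboxylate with allyl bromide and KHCO3 in DMF returns 9 and bypasses steps 5 and 6.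

Step 12. Transesterification of a hindered imide with a free α-hydroxyl by an allyl alkoxide may be slow or may open the oxazolidinone ring. The fallback sets out from 19 and comes back at 20. Hydrolysis with LiOH/H2O2 (THF/H2O, 0 °C, Na2SO3 work-up) removes the auxiliary and gives (R)-3-[3,4-bis(allyloxy)phenyl]-2-hydroxypropanoic acid F3. Its carboxylate is then alkylated selectively with allyl bromide and KHCO3 in DMF at rt; the secondary hydroxyl does not react under these conditions, and the product is 20.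

Step 13. The α-hydroxy ester is a hindered, weakly nucleophilic alcohol and the acid chloride carries sensitive functionality. The fallback sets out from 20 (with aldehyde 10) and comes back at 22. Alcohol 20 is heated with Meldrum's acid in toluene at 100 °C to give the malonic half ester 3-{[(2R)-1-(allyloxy)-3-[3,4-bis(allyloxy)phenyl]-1-oxopropan-2-yl]oxy}-3-oxopropanoic acid F4. F4 then undergoes a decarboxylative Knoevenagel–Doebner condensation with aldehyde 10 (pyridine, catalytic piperidine, 60 °C). This builds the (E)-cinnamate C=C bond with the ester linkage already in place and gives 22 directly, so step 8 is also bypassed.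

## Further compounds

F1 | step 5 | 2-[2-(allyloxy)-5-(1,3-dioxolan-2-yl)phenoxy]acetic acid | OC(=O)COc1cc(C2OCCO2)ccc1OCC=C
F2 | step 5 | (Z)-2-[2-(allyloxy)-5-(1,3-dioxolan-2-yl)phenoxy]-3-[3,4-bis(allyloxy)phenyl]prop-2-enoic acid | C=CCOc1ccc(C2OCCO2)cc1O/C(=C\c1ccc(OCC=C)c(OCC=C)c1)C(=O)O
F3 | step 12 | (R)-3-[3,4-bis(allyloxy)phenyl]-2-hydroxypropanoic acid | O[C@H](Cc1ccc(OCC=C)c(OCC=C)c1)C(=O)O
F4 | step 13 | 3-{[(2R)-1-(allyloxy)-3-[3,4-bis(allyloxy)phenyl]-1-oxopropan-2-yl]oxy}-3-oxopropanoic acid | OC(=O)CC(=O)O[C@H](Cc1ccc(OCC=C)c(OCC=C)c1)C(=O)OCC=C
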